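**Plan**

- Retrosynthesis: the C3–H of ring C of the target flavanone is exchanged for a temporary C3–O bond, the O1–C2 bond is cut to give a 2'-oxygenated chalcone oxirane, the oxirane is cut back to the enone, the Cα=Cβ bond is cut by retro-aldol, and the two aryl–prenyl bonds are cut to a diiodide.
- Forward: ring A is completed first (diiodination, MOM protection, double Stille prenylation), the three-carbon chain and ring B are joined by Claisen–Schmidt condensation, the enone is epoxidised, acid closes ring C through O1–C2, and the C3 oxygen is then removed.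
- Enabling feature: C2 of ring C is a benzylic ether carbon β to the C4 ketone and is lost by retro-oxa-Michael opening if set alone. C2 and C3 are Cβ and Cα of a chalcone enone, so an oxygen on C3, which cannot epimerise by ring opening, can hold C2 as its trans partner.
- Stereochemistry: the peptide-controlled epoxidation sets Cα (R), which becomes C3 (R). Cβ may ionise in the acid step, but the fixed C3 carbinol places the anisyl group trans, giving (2R,3R). Removing the C3 oxygen leaves the same C2 geometry, now named 2S.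

Key step: step 5

Assumption: poly-L-leucine is taken to expose the same enone face of this 2'-alkoxychalcone as it does for chalcone itself, giving the (αR,βS) oxirane; if the sense proved reversed, poly-D-leucine would be used.

**Route**

Step 1
Reactants: 1 2,4-dihydroxyacetophenone
Product: 2 1-(2,4-dihydroxy-3,5-diiodophenyl)ethanone
Conditions: I2, HIO3, EtOH–H2O, 40 °C
Reagents that add atoms: iodine ([I][I]); iodic acid (OI(=O)=O)
Why: Electrophilic aromatic iodination should occur only at C3 and C5, the two positions ortho/para to both hydroxyls, while HIO3 reoxidises iodide so that all iodine ends on carbon.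

Step 2
Reactants: 2 1-(2,4-dihydroxy-3,5-diiodophenyl)ethanone
Product: 3 1-[3,5-diiodo-2,4-bis(methoxymethoxy)phenyl]ethanone
Conditions: NaH, MOMCl, DMF, 0 °C to rt
Reagents that add atoms: chloromethyl methyl ether (COCCl)
Why: Williamson-type O-alkylation of both phenoxides should proceed once NaH has broken the hydrogen-bonded chelate of the 2-hydroxyl, giving base-stable acetals for the next three steps.

Step 3
Reactants: 3 1-[3,5-diiodo-2,4-bis(methoxymethoxy)phenyl]ethanone; 4 tributyl(3-methylbut-2-enyl)stannane
Product: 5 1-[2,4-bis(methoxymethoxy)-3,5-bis(3-methylbut-2-enyl)phenyl]ethanone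
Conditions: Pd(PPh3)4 (10 mol %), DMF, 100 °C
Reagents that add atoms: none
Why: A double Stille cross-coupling on zerovalent palladium should replace both aryl iodides, transmetallation at the tin-bearing carbon delivering the linear prenyl groups, with the ketone and MOM ethers inert.

Step 4
Reactants: 5 1-[2,4-bis(methoxymethoxy)-3,5-bis(3-methylbut-2-enyl)phenyl]ethanone; 6 4-methoxybenzaldehyde
Product: 7 (E)-1-[2,4-bis(methoxymethoxy)-3,5-bis(3-methylbut-2-enyl)phenyl]-3-(4-methoxyphenyl)prop-2-en-1-one
Conditions: KOH, EtOH, rt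
Reagents that add atoms: none
Why: Claisen–Schmidt condensation (crossed aldol then E1cB dehydration) with a non-enolisable aldehyde should give the E-enone, and the protected 2'-oxygen cannot cyclise to a flavanone.

Step 5
Reactants: 7 (E)-1-[2,4-bis(methoxymethoxy)-3,5-bis(3-methylbut-2-enyl)phenyl]-3-(4-methoxyphenyl)prop-2-en-1-one
Product: 8 [(2R,3S)-3-(4-methoxyphenyl)oxiran-2-yl][2,4-bis(methoxymethoxy)-3,5-bis(3-methylbut-2-enyl)phenyl]methanone
Conditions: urea–H2O2, DBU, poly-L-leucine (immobilised on silica), THF, rt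
Reagents that add atoms: urea–hydrogen peroxide adduct (NC(N)=O.OO)
Why: DBU and urea–H2O2 generate hydroperoxide anion, which adds to Cβ of the enone while the carbonyl is held by hydrogen bonds to the free NH groups at the N-terminus of the α-helical poly-L-leucine, and the resulting peroxy-enolate displaces hydroxide from the proximal peroxide oxygen (Weitz–Scheffer pathway). The closest known reaction type is the Juliá–Colonna epoxidation of chalcones, including 2'-alkoxy chalcones, in its non-aqueous urea–H2O2/DBU form. The oxirane closes 3-exo-tet at oxygen, the Cβ–O bond forming first and the Cα–O bond second. Cα (R) and Cβ (S) are both set by catalyst control, the L-peptide helix exposing one enone face, and their trans relationship follows from closure of the enolate in the conformation that keeps the aroyl and anisyl groups apart. The step needs chemoselectivity for the enone over the two trisubstituted prenyl alkenes, which the nucleophilic oxidant secures because it does not attack electron-rich double bonds. The 2'-MOM ether keeps the 2'-oxygen from forming a phenoxide that would deactivate the enone or cyclise to a racemic flavanone.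

Step 6
Reactants: 8 [(2R,3S)-3-(4-methoxyphenyl)oxiran-2-yl][2,4-bis(methoxymethoxy)-3,5-bis(3-methylbut-2-enyl)phenyl]methanone
Product: 11 (2R,3R)-3,7-dihydroxy-2-(4-methoxyphenyl)-6,8-bis(3-methylbut-2-enyl)-2,3-dihydrochromen-4-one, via bis-MOM β-methoxy alcohol 9 (not isolated), via free-phenol β-methoxy alcohol 10 (not isolated)
Conditions: HCl (1.25 M in MeOH), THF co-solvent, rt then 45 °C
Reagents that add atoms: none
Why: Methanolic HCl should first open the anisyl-activated oxirane at Cβ by solvolysis with the Cα–O bond untouched (9), then cleave both MOM acetals by acetal exchange (10), and the 2'-phenol finally captures the reversibly ionised benzylic carbon in a six-membered-ring SN1-type etherification in which the fixed C3 carbinol places the anisyl group trans (both substituents equatorial), so that C2 is set as R under control by C3, as known for acid cyclisation of 2'-MOM chalcone oxiranes to trans-dihydroflavonols.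

Step 7
Reactants: 11 (2R,3R)-3,7-dihydroxy-2-(4-methoxyphenyl)-6,8-bis(3-methylbut-2-enyl)-2,3-dihydrochromen-4-one
Product: 12 [(2R,3R)-3-acetyloxy-2-(4-methoxyphenyl)-6,8-bis(3-methylbut-2-enyl)-4-oxo-2,3-dihydrochromen-7-yl] acetate
Conditions: Ac2O, pyridine, DMAP (cat.), CH2Cl2, 0 °C to rt
Reagents that add atoms: acetic anhydride (CC(=O)OC(C)=O)
Why: DMAP-catalysed acylation should turn the C3 carbinol into a leaving group for the reductive cleavage and mask the 7-phenol, without touching C2 or C3 at this temperature.

Step 8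
Reactants: 12 [(2R,3R)-3-acetyloxy-2-(4-methoxyphenyl)-6,8-bis(3-methylbut-2-enyl)-4-oxo-2,3-dihydrochromen-7-yl] acetate
Product: 13 [(2S)-2-(4-methoxyphenyl)-6,8-bis(3-methylbut-2-enyl)-4-oxo-2,3-dihydrochromen-7-yl] acetate
Conditions: SmI2 (2.2 equiv.), THF–MeOH, −78 °C
Reagents that add atoms: none
Why: Reductive cleavage of an α-acyloxy ketone by SmI2 should proceed through the aryl ketyl, loss of acetate from C3 after the second electron transfer, and protonation of the samarium enolate by methanol at −78 °C before it can expel O1, so that C2 keeps its geometry and is renamed S only because C3 has lost its oxygen.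

Step 9
Reactants: 13 [(2S)-2-(4-methoxyphenyl)-6,8-bis(3-methylbut-2-enyl)-4-oxo-2,3-dihydrochromen-7-yl] acetate
Product: 14 (2S)-7-hydroxy-2-(4-methoxyphenyl)-6,8-bis(3-methylbut-2-enyl)-2,3-dihydrochromen-4-one (the target flavanone)
Conditions: NH4OAc, MeOH–H2O, rt
Reagents that add atoms: none
Why: NH4OAc-mediated methanolysis of the aryl acetate (transesterification under near-neutral conditions) should free the acidic 7-phenol without generating the ring-C enolate whose ring opening would racemise C2.

**Compound list**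

1 | 2,4-dihydroxyacetophenone | CC(=O)c1ccc(O)cc1O | starting material
2 | 1-(2,4-dihydroxy-3,5-diiodophenyl)ethanone | Ic1cc(C(C)=O)c(O)c(c1O)I | intermediate
3 | 1-[3,5-diiodo-2,4-bis(methoxymethoxy)phenyl]ethanone | Ic1cc(C(C)=O)c(OCOC)c(c1OCOC)I | intermediate
4 | tributyl(3-methylbut-2-enyl)stannane | CC(C)=CC[Sn](CCCC)(CCCC)CCCC | starting material
5 | 1-[2,4-bis(methoxymethoxy)-3,5-bis(3-methylbut-2-enyl)phenyl]ethanone | CC(=O)c1cc(CC=C(C)C)c(OCOC)c(CC=C(C)C)c1OCOC | intermediate
6 | 4-methoxybenzaldehyde | COc1ccc(C=O)cc1 | starting material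
7 | (E)-1-[2,4-bis(methoxymethoxy)-3,5-bis(3-methylbut-2-enyl)phenyl]-3-(4-methoxyphenyl)prop-2-en-1-one | COc1ccc(/C=C/C(=O)c2cc(CC=C(C)C)c(OCOC)c(CC=C(C)C)c2OCOC)cc1 | intermediate
8 | [(2R,3S)-3-(4-methoxyphenyl)oxiran-2-yl][2,4-bis(methoxymethoxy)-3,5-bis(3-methylbut-2-enyl)phenyl]methanone, the (αR,βS) trans-oxirane | COc1ccc([C@@H]2O[C@H]2C(=O)c3cc(CC=C(C)C)c(OCOC)c(CC=C(C)C)c3OCOC)cc1 | intermediate
9 | (2R)-1-[2,4-bis(methoxymethoxy)-3,5-bis(3-methylbut-2-enyl)phenyl]-2-hydroxy-3-methoxy-3-(4-methoxyphenyl)propan-1-one, C3 epimers | COc1ccc(C(OC)[C@@H](O)C(=O)c2cc(CC=C(C)C)c(OCOC)c(CC=C(C)C)c2OCOC)cc1 | intermediate (not isolated)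
10 | (2R)-1-[2,4-dihydroxy-3,5-bis(3-methylbut-2-enyl)phenyl]-2-hydroxy-3-methoxy-3-(4-methoxyphenyl)propan-1-one, C3 epimers | COc1ccc(C(OC)[C@@H](O)C(=O)c2cc(CC=C(C)C)c(O)c(CC=C(C)C)c2O)cc1 | intermediate (not isolated)
11 | (2R,3R)-3,7-dihydroxy-2-(4-methoxyphenyl)-6,8-bis(3-methylbut-2-enyl)-2,3-dihydrochromen-4-one, trans | COc1ccc([C@@H]2[C@@H](O)C(=O)c3cc(CC=C(C)C)c(O)c(CC=C(C)C)c3O2)cc1 | intermediate
12 | [(2R,3R)-3-acetyloxy-2-(4-methoxyphenyl)-6,8-bis(3-methylbut-2-enyl)-4-oxo-2,3-dihydrochromen-7-yl] acetate | COc1ccc([C@@H]2[C@@H](OC(C)=O)C(=O)c3cc(CC=C(C)C)c(OC(C)=O)c(CC=C(C)C)c3O2)cc1 | intermediate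
13 | [(2S)-2-(4-methoxyphenyl)-6,8-bis(3-methylbut-2-enyl)-4-oxo-2,3-dihydrochromen-7-yl] acetate | COc1ccc([C@@H]2CC(=O)c3cc(CC=C(C)C)c(OC(C)=O)c(CC=C(C)C)c3O2)cc1 | intermediate
14 | (2S)-7-hydroxy-2-(4-methoxyphenyl)-6,8-bis(3-methylbut-2-enyl)-2,3-dihydrochromen-4-one, the target flavanone | COc1ccc([C@@H]2CC(=O)c3cc(CC=C(C)C)c(O)c(CC=C(C)C)c3O2)cc1 | target

**Step count and risks**

Total step count: 9. Longest linear sequence: 9 steps (1 to 14).

Steps most likely to fail:

Step 6. The anisyl-stabilised benzylic cation may undergo 1,2-aroyl migration instead of ring closure, the freed phenols may add to the neighbouring prenyl double bonds under the acid (chroman formation), and prolonged acid may enolise C3 and erode the relay. The fallback sets out from 8 and comes back at 11, avoiding Brønsted acid and cationic closure altogether. Me3SiOTf with 2,2'-bipyridyl in CH2Cl2 at 0 °C should exchange both aryl MOM ethers for trimethylsilyl ethers, giving [(2R,3S)-3-(4-methoxyphenyl)oxiran-2-yl][3,5-bis(3-methylbut-2-enyl)-2,4-bis(trimethylsilyloxy)phenyl]methanone F1. K2CO3 in MeOH at 0 °C then releases the 2'-phenoxide, which should open the oxirane at Cβ by direct SN2 attack with inversion to give 11; survival of the oxirane under the buffered silyl triflate is the point to test first.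

Step 8. The samarium enolate may expel O1 before it is protonated, opening ring C to the chalcone and losing C2, or the product ketone may be reduced further. The fallback sets out from 11 and comes back at 14, using a radical Barton–McCombie deoxygenation that never forms an enolate. The 7-phenol is silylated selectively (TBSCl, imidazole, DMF) to (2R,3R)-7-[tert-butyl(dimethyl)silyl]oxy-3-hydroxy-2-(4-methoxyphenyl)-6,8-bis(3-methylbut-2-enyl)-2,3-dihydrochromen-4-one F2. The C3 hydroxyl is then converted with PhOC(S)Cl, pyridine and DMAP into O-[(2R,3R)-7-[tert-butyl(dimethyl)silyl]oxy-2-(4-methoxyphenyl)-6,8-bis(3-methylbut-2-enyl)-4-oxo-2,3-dihydrochromen-3-yl] O-phenyl carbonothioate F3. Bu3SnH and AIBN in toluene at 80 °C should cleave the C3–O bond homolytically to (2S)-7-[tert-butyl(dimethyl)silyl]oxy-2-(4-methoxyphenyl)-6,8-bis(3-methylbut-2-enyl)-2,3-dihydrochromen-4-one F4, and KHF2 in MeOH at rt removes the aryl silyl ether to give 14.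

Step 5. Hydroperoxide addition to this twisted, electron-rich 2'-alkoxy enone may be slow and poorly face-selective, so that uncatalysed background epoxidation lowers the enantiomeric purity. The fallback sets out from 5 and 6 and comes back at 8, building the oxirane by C–C bond formation instead of oxidation. The lithium enolate of 5 (LiN(SiMe3)2, THF, −78 °C) is chlorinated with p-toluenesulfonyl chloride to 2-chloro-1-[2,4-bis(methoxymethoxy)-3,5-bis(3-methylbut-2-enyl)phenyl]ethanone F5. An asymmetric Darzens condensation of this chloro ketone with 6 under a cinchona-derived quaternary ammonium phase-transfer catalyst (LiOH·H2O, CH2Cl2, 0 °C), the pseudo-enantiomer being chosen to give the (αR,βS) series, should then close the trans-oxirane 8 with no oxidant near the prenyl groups.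

Further compounds

F1 | step 6 | [(2R,3S)-3-(4-methoxyphenyl)oxiran-2-yl][3,5-bis(3-methylbut-2-enyl)-2,4-bis(trimethylsilyloxy)phenyl]methanone | COc1ccc([C@@H]2O[C@H]2C(=O)c3cc(CC=C(C)C)c(O[Si](C)(C)C)c(CC=C(C)C)c3O[Si](C)(C)C)cc1
F2 | step 8 | (2R,3R)-7-[tert-butyl(dimethyl)silyl]oxy-3-hydroxy-2-(4-methoxyphenyl)-6,8-bis(3-methylbut-2-enyl)-2,3-dihydrochromen-4-one | COc1ccc([C@@H]2[C@@H](O)C(=O)c3cc(CC=C(C)C)c(O[Si](C)(C)C(C)(C)C)c(CC=C(C)C)c3O2)cc1
F3 | step 8 | O-[(2R,3R)-7-[tert-butyl(dimethyl)silyl]oxy-2-(4-methoxyphenyl)-6,8-bis(3-methylbut-2-enyl)-4-oxo-2,3-dihydrochromen-3-yl] O-phenyl carbonothioate | COc1ccc([C@@H]2[C@@H](OC(=S)Oc4ccccc4)C(=O)c3cc(CC=C(C)C)c(O[Si](C)(C)C(C)(C)C)c(CC=C(C)C)c3O2)cc1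
F4 | step 8 | (2S)-7-[tert-butyl(dimethyl)silyl]oxy-2-(4-methoxyphenyl)-6,8-bis(3-methylbut-2-enyl)-2,3-dihydrochromen-4-one | COc1ccc([C@@H]2CC(=O)c3cc(CC=C(C)C)c(O[Si](C)(C)C(C)(C)C)c(CC=C(C)C)c3O2)cc1
F5 | step 5 | 2-chloro-1-[2,4-bis(methoxymethoxy)-3,5-bis(3-methylbut-2-enyl)phenyl]ethanone | ClCC(=O)c1cc(CC=C(C)C)c(OCOC)c(CC=C(C)C)c1OCOC
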